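At 220 h north-west holds a larger share of its Sbt in Pdt than north-east, although its charge of Sbt is weaker.

| flask | Sbt | Ptn | time |
|---|---|---|---|
| north-east | 0.200 M | 0.600 M |  |
| north-west | 0.0800 M | 0.480 M |  |
| east | 0.200 M | 1.20 M |  |
| north | 0.200 M | 0.600 M | 660 h |

| run | time / h | [Pdt] / M |
|---|---|---|
| north-east run | 28 | 0.0571 |
| north-east run | 55 | 0.0682 |
| north-east run | 82 | 0.0751 |
| north-east run | 110 | 0.0767 |
| north-east run | 140 | 0.0767 |
| north-east run | 160 | 0.0778 |
| north-east run | 190 | 0.0788 |
| north-east run | 220 | 0.0797 |
| north-west run | 28 | 0.0278 |
| north-west run | 55 | 0.0349 |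
| north-west run | 82 | 0.0373 |
| north-west run | 110 | 0.0395 |
| north-west run | 140 | 0.0409 |
| north-west run | 160 | 0.0398 |
| north-west run | 190 | 0.0430 |
| north-west run | 220 | 0.0417 |
| east run | 28 | 0.0894 |
| east run | 55 | 0.1003 |
| east run | 82 | 0.1055 |
| east run | 110 | 0.1058 |
| east run | 140 | 0.1083 |
| east run | 160 | 0.1090 |
| east run | 190 | 0.1085 |
| east run | 220 | 0.1079 |

(each reading ± 0.001 M)

- Overall: Sbt + Ptn -> Pdt.
- Constant volume, constant temperature.
- "The second partner" is Ptn.
- An order is taken over about fifteen percent of the charge, up and down.

1. reaction order in [Sbt] at the outset, round the charge of the north-east run, defined at two percent of the Sbt turned into Pdt (one fixed amount of Pdt, the same in the runs compared)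
2. reaction order in [Ptn] at the outset, round the charge of the north-east run, defined at two percent of the Sbt turned into Pdt
3. Pdt in the north run at 660 h, as a share of the Sbt charged

The small table below sets the charge ratio beside the share of Sbt found as Pdt at the last reading, 220 h.

| run | Sbt/Ptn charged | Pdt as share of Sbt charged |
|---|---|---|
| north-east | 0.333 | 39.8% |
| north-west | 0.167 | 52.1% |
| east | 0.167 | 53.9% |

The first row has the higher ratio and the lower share. The other two rows have equal ratios, and their shares lie 1.8 percentage points apart, while one north-west share carries a scatter of 1.25%. So in these runs, at that reading, the share goes with the ratio, and what strength does at equal ratio may be to change the pace.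

East is 2.50 times as strong as north-west in both partners. Call this the clock factor: if every rate goes as the square of strength, then at equal ratio and equal temperature the stronger flask shows that many times the Pdt at the time divided by it. In logarithms, the two curves should then lie 0.398 apart along both axes. As a check, north-west at 140 h and east at 55 h differ 2.55-fold in time and 2.45-fold in Pdt.

The same assumption makes the two orders add to 2 in the reckoning here. The first north-east reading, at 28 h, already shows 28.5% of the Sbt as Pdt, against the two percent at which the orders are defined, so this reckoning gives no split between them.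

For the tail, a rough reckoning serves. The east readings gain a factor 1.02 from 82 h to 220 h, a stretch of 2.68 in time, and the north run, charged as north-east, asks for 3.00 in time beyond the last north-east reading. Borrowed across ratios, that factor gives an estimate of 40.8% for the north run at 660 h.

The forecast gives an order of 0.9 in Sbt, an order of 1 in Ptn and 41% for the north run, noting that “North-east is still creeping at 220 h”.

    Sbt ⇌ Imd, settled at all times (0.1840)
    Imd + Ptn → Pdt (0.3535 M⁻¹ h⁻¹)
    2 Sbt → Q (0.3420 M⁻¹ h⁻¹)
    2 Ptn → E (0.01670 M⁻¹ h⁻¹)

The north run holds 40.2% of its Sbt charged as Pdt at 660 h, which is 0.0805 M of Pdt, and the orders are 1.0 in Sbt and 1.1 in Ptn. The Pdt made comes to half of the Sbt charged at 52.0 h in east and at 130 h in north-west, and the clock factor 2.50 times the east time gives 130 h. For a quarter of the Sbt charged, east needs 6.41 h; the same factor gives 16.0 h, and north-west takes 16.0 h.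

(The runs are calculated with made-up constants; noise was put on by code.)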